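The route rests on cutting ring A at C1–C10 and C4–C5. Ring B of the target holds oxygen at C6, methyl groups on C8 and C10 and functional carbons at C7 and C9, which is the substitution pattern of 2,6-dimethylbenzoquinone, whereas ring A is only a gem-dimethylcyclohexane. An enantioselective Diels–Alder reaction of quinone 1 with diene 2 therefore closes ring A, fixes C10 and supplies both ring-B carbonyls and the C7=C8 alkene in one operation from two purchased compounds. Afterwards the C9 oxygen is transposed to C7 while C11 is added, C8 is hydroxylated through a dienolate, and the Z-diene is attached by B-alkyl Suzuki coupling.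

Key step: step 1

Notation: labdane numbering is used throughout (ring A = C1–C5, C10; ring B = C5–C10; C17 = methyl on C8; C20 = methyl on C10). "Syn" and "anti" refer to the C10 methyl (C20); absolute configurations are those of the SMILES strings.

Assumption: the (S)-diphenylprolinol-derived oxazaborolidinium ion is taken to expose the quinone face that leads to 3, by analogy with acrylate cycloadditions of this catalyst family. If correlation of 3 shows the opposite sense, the (R)-antipode is used and nothing else changes.

Remark: the C6 configuration written for 6–11 is the one expected from hydride attack anti to C20. The other epimer would serve equally, because C6 is re-set in step 9.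

Step 1
Reactants: 1 2,6-dimethyl-1,4-benzoquinone; 2 4-methylpenta-1,3-diene
Product: 3 (4aS,8aR)-2,5,5,8a-tetramethyl-4a,5,8,8a-tetrahydronaphthalene-1,4-dione (cis-fused C6,C9-ene-dione; H5 syn to C20; C2=C3 and C7=C8 alkenes)
Conditions: (S)-3,3-diphenyl-1-(o-tolyl)tetrahydro-1H,3H-pyrrolo[1,2-c][1,3,2]oxazaborole (20 mol %), Tf2NH (20 mol %), 2 (5 equiv, slow addition), CH2Cl2, −78 → −40 °C
Reagents that add atoms: none
Why: Asynchronous concerted [4+2] cycloaddition of a Lewis-acid-activated quinone, the closest known reaction type being the oxazaborolidinium-catalysed Diels–Alder reaction of alkyl benzoquinones with simple dienes. The boron cation binds the more basic carbonyl flanked by two CH groups (future C6), so the methyl-bearing β-carbon (future C10) is the electrophilic terminus and takes the nucleophilic CH2 end of 2 (C1), while the CMe2 end (C4) closes onto the CH carbon (future C5). Ring A is closed by this intermolecular cycloaddition, which forms C1–C10 and C4–C5 in one step. C10 is set by the catalyst, whose aryl group shields one face of the two symmetry-equivalent quinone alkenes, and C5 follows from suprafacial addition (cis fusion) and is corrected in step 3. The step needs one orientation and one enantioface: the orientation is secured by coordination at the unhindered carbonyl, and since each diene terminus carries two identical groups the endo/exo mode influences only the sense of induction. The cis-methyl of 2 disfavours the s-cis conformer, hence the excess of diene and its slow addition at low temperature.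

Step 2
Reactants: 3 cis-fused ene-dione with C2=C3 alkene
Product: 4 (4aS,8aR)-2,5,5,8a-tetramethyl-4a,5,6,7,8,8a-hexahydronaphthalene-1,4-dione (cis-fused ene-dione, ring A saturated)
Conditions: H2 (1 atm), RhCl(PPh3)3 (5 mol %), benzene–EtOH, rt
Reagents that add atoms: none
Why: Homogeneous hydrogenation with Wilkinson's catalyst, which discriminates by alkene substitution, saturates the cis-disubstituted C2=C3 bond and leaves the trisubstituted, electron-poor C7=C8 bond alone; no stereocentre is formed.

Step 3
Reactants: 4 cis-fused ene-dione
Product: 5 (4aR,8aR)-2,5,5,8a-tetramethyl-4a,5,6,7,8,8a-hexahydronaphthalene-1,4-dione (trans-fused ene-dione; H5 anti to C20)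
Conditions: DBU (0.2 equiv), CH2Cl2, rt
Reagents that add atoms: none
Why: Base-mediated thermodynamic epimerisation α to the C6 ketone (via the C5=C6 enolate) converts the cis adduct into the trans-decalin with H5 anti to C20, the quaternary C10 being unable to change.

Step 4
Reactants: 5 trans-fused ene-dione
Product: 6 trans-fused 6-hydroxy-7-en-9-one (6-OH syn to C20, axial)
Conditions: NaBH4, CeCl3·7H2O, MeOH, −78 °C
Reagents that add atoms: none
Why: Luche 1,2-reduction is expected at the C6 carbonyl, which is less shielded than the C9 carbonyl next to quaternary C10 and the methyl-bearing C8; hydride approaches anti to C20 and the axial C4 methyl, so the 6-OH comes out syn to C20, a centre that is re-set in step 9.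

Step 5
Reactants: 6 6-hydroxy-7-en-9-one
Product: 7 6-O-triethylsilyl ether of 6
Conditions: Et3SiOTf, 2,6-lutidine, CH2Cl2, −78 → 0 °C
Reagents that add atoms: triethylsilyl trifluoromethanesulfonate, CC[Si](CC)(CC)OS(=O)(=O)C(F)(F)F
Why: Silyl ether formation with a silyl triflate and a hindered pyridine base is the standard way to protect a congested secondary alcohol and masks O6 against the organolithium and chromium reagents that follow.

Step 6
Reactants: 7 6-silyloxy-7-en-9-one
Product: 8 C9 tertiary allylic alcohol (9-OH syn to C20, new methyl C11 anti; C7=C8 alkene; 6-OSiEt3 syn)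
Conditions: MeLi, Et2O, −78 → 0 °C; then H2O
Reagents that add atoms: methyllithium, [Li]C
Why: 1,2-Addition of an organolithium to the only remaining, non-enolisable enone carbonyl (C9) installs C11; attack anti to C20 is expected, but the carbinol centre is erased in step 7.

Step 7
Reactants: 8 C9 tertiary allylic alcohol
Product: 9 7-oxo-8(9)-ene (tetrasubstituted enone carrying C17 on C8 and C11 on C9; 6-OSiEt3 syn to C20)
Conditions: pyridinium chlorochromate [C5H5NH][CrO3Cl], 4 Å molecular sieves, CH2Cl2, rt
Reagents that add atoms: none
Why: Babler–Dauben oxidative transposition: the chromate ester of the tertiary allylic alcohol undergoes a [3,3] shift to C7 and is oxidised there, which moves the former C9 oxygen to C7 and leaves the tetrasubstituted C8=C9 enone; no stereocentre is formed.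

Step 8
Reactants: 9 7-oxo-8(9)-ene
Product: 11 8-hydroxy-7-oxo-9(11)-ene (8-OH anti to C20; C17 syn; exocyclic C9=C11 methylene; 6-OSiEt3 syn), via potassium dienolate 10 (not isolated)
Conditions: KN(SiMe3)2, THF, −78 → 0 °C; then 2-(phenylsulfonyl)-3-phenyloxaziridine, −78 °C; then H2O
Reagents that add atoms: 2-(phenylsulfonyl)-3-phenyloxaziridine, O=S(=O)(c1ccccc1)N1OC1c1ccccc1
Why: Davis oxaziridine hydroxylation of an extended enolate: γ-deprotonation at the C11 methyl is favoured because the lone C6 hydrogen is pseudo-equatorial and poorly aligned with the carbonyl, and the dienolate reacts at its α-carbon C8 on the face anti to C20 and the axial 6-silyloxy group, which sets C8 (OH anti, C17 syn to C20) and releases the C9=C11 methylene.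

Step 9
Reactants: 11 8-hydroxy-7-oxo-9(11)-ene with 6-OSiEt3 syn to C20
Product: 12 C6 epimer of 11 (6-OSiEt3 anti to C20, equatorial)
Conditions: DBU (0.3 equiv), toluene, 60 °C
Reagents that add atoms: none
Why: Base-mediated epimerisation of an α-silyloxy ketone through the C6 enol, the only one possible because C8 is quaternary, moves the 6-substituent from the axial position, where it clashes with the C4, C8 and C10 methyls, to the equatorial one anti to C20.

Step 10
Reactants: 12 8-hydroxy-7-ketone with 6-OSiEt3 anti to C20
Product: 13 7,8-diol (7-OH syn to C20, equatorial; 8-OH anti; 6-OSiEt3 anti; C9=C11 methylene)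
Conditions: NaBH4, MeOH, 0 °C
Reagents that add atoms: none
Why: Sodium borohydride reduction of a cyclohexanone by axial attack of a small hydride from the face anti to C20 and the axial C17 gives the equatorial 7-OH syn to C20.

Step 11
Reactants: 13 7,8-diol
Product: 14 7-acetate of 13 (8-OH free)
Conditions: Ac2O, pyridine, DMAP (cat.), CH2Cl2, rt
Reagents that add atoms: acetic anhydride, CC(=O)OC(C)=O
Why: DMAP-catalysed acylation esterifies the only secondary hydroxyl (O7), the tertiary 8-OH being too hindered to react at room temperature.

Step 12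
Reactants: 15 prop-2-yn-1-ol
Product: 17 (Z)-3-iodo-2-methylprop-2-en-1-ol, via alkenylmagnesium alkoxide 16 (not isolated)
Conditions: MeMgBr (2.5 equiv), CuI (10 mol %), THF, −10 °C → rt; then I2, −78 → 0 °C; then H2O
Reagents that add atoms: methylmagnesium bromide, C[Mg]Br; iodine, II
Why: Copper-catalysed anti-carbomagnesiation of a propargylic alkoxide places methyl on C2 and magnesium on C3 cis to the CH2O group through a five-membered chelate, and iodinolysis with retention gives the Z-iodoalkene.

Step 13
Reactants: 17 (Z)-3-iodo-2-methylprop-2-en-1-ol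
Product: 18 (Z)-3-iodo-2-methylprop-2-enal
Conditions: MnO2 (activated, excess), CH2Cl2, rt, dark
Reagents that add atoms: none
Why: Manganese dioxide oxidation of the allylic alcohol under neutral conditions gives the enal without touching the C–I bond or the alkene geometry.

Step 14
Reactants: 18 (Z)-3-iodo-2-methylprop-2-enal
Product: 19 (Z)-1-iodo-2-methylbuta-1,3-diene (iodine cis to the vinyl group; kept as a solution)
Conditions: Ph3PCH3Br, KN(SiMe3)2, THF, 0 °C; then 18, −78 → 0 °C, dark
Reagents that add atoms: methyltriphenylphosphonium bromide, C[P+](c1ccccc1)(c1ccccc1)c1ccccc1.[Br-]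
Why: Wittig methylenation converts the aldehyde into the terminal vinyl group and does not involve the trisubstituted alkene, whose Z geometry is kept.

Step 15
Reactants: 14 7-acetate with C9=C11 methylene; 19 (Z)-1-iodo-2-methylbuta-1,3-diene
Product: 21 6-O-triethylsilyl ether of the target (C11 syn to C20; H9 anti; 12Z-diene), via B-alkyl-9-BBN borane 20 (not isolated)
Conditions: (9-BBN)2 (2 equiv), THF, 60 °C; then 19, Pd(dppf)Cl2 (dppf = 1,1'-bis(diphenylphosphino)ferrocene, 10 mol %), AsPh3, K3PO4 (3 M aq.), DMF, rt, dark
Reagents that add atoms: none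
Why: Hydroboration puts boron on the terminal C11 and hydrogen on C9 from the face anti to the two flanking axial methyls (C17 and C20), which sets C9 with H anti to C20, and the B-alkyl Suzuki–Miyaura coupling then joins C11 to the dienyl iodide with retention of its Z geometry.

Step 16
Reactants: 21 6-O-triethylsilyl ether of the target
Product: 22 CNP0225877.2
Conditions: HF·pyridine, pyridine, THF, 0 °C → rt
Reagents that add atoms: none
Why: Fluoride-mediated desilylation under buffered, mildly acidic conditions frees O6 without the base that could move the acetyl group from O7 to O6 and without harming the diene or the tertiary alcohol.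

Compound list
1 | 2,6-dimethyl-1,4-benzoquinone | CC1=CC(=O)C=C(C)C1=O | starting material
2 | 4-methylpenta-1,3-diene | CC(C)=CC=C | starting material
3 | (4aS,8aR)-2,5,5,8a-tetramethyl-4a,5,8,8a-tetrahydronaphthalene-1,4-dione (cis-fused adduct) | O=C1C(C)=CC(=O)[C@H]2C(C)(C)C=CC[C@]21C | intermediate
4 | (4aS,8aR)-2,5,5,8a-tetramethyl-4a,5,6,7,8,8a-hexahydronaphthalene-1,4-dione (cis-fused) | O=C1C(C)=CC(=O)[C@H]2C(C)(C)CCC[C@]21C | intermediate
5 | (4aR,8aR)-2,5,5,8a-tetramethyl-4a,5,6,7,8,8a-hexahydronaphthalene-1,4-dione (trans-fused) | O=C1C(C)=CC(=O)[C@@H]2C(C)(C)CCC[C@]21C | intermediate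
6 | trans-fused 6-hydroxy-7-en-9-one, 6-OH syn to C20 | O=C1C(C)=C[C@H](O)[C@@H]2C(C)(C)CCC[C@]21C | intermediate
7 | 6-O-triethylsilyl ether of 6 | O=C1C(C)=C[C@H](O[Si](CC)(CC)CC)[C@@H]2C(C)(C)CCC[C@]21C | intermediate
8 | C9 tertiary allylic alcohol (9-OH syn, C11 anti to C20), 6-OSiEt3 | C[C@@]1(O)C(C)=C[C@H](O[Si](CC)(CC)CC)[C@@H]2C(C)(C)CCC[C@]21C | intermediate
9 | 7-oxo-8(9)-ene, 6-OSiEt3 syn to C20 | CC1=C(C)C(=O)[C@H](O[Si](CC)(CC)CC)[C@@H]2C(C)(C)CCC[C@]21C | intermediate
10 | potassium 7-oxido-7,9(11)-dienolate of 9 | [K+].C=C1C(C)=C([O-])[C@H](O[Si](CC)(CC)CC)[C@@H]2C(C)(C)CCC[C@]21C | intermediate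
11 | 8-hydroxy-7-oxo-9(11)-ene, 8-OH anti, 6-OSiEt3 syn to C20 | C=C1[C@@](C)(O)C(=O)[C@H](O[Si](CC)(CC)CC)[C@@H]2C(C)(C)CCC[C@]21C | intermediate
12 | C6 epimer of 11, 6-OSiEt3 anti to C20 | C=C1[C@@](C)(O)C(=O)[C@@H](O[Si](CC)(CC)CC)[C@@H]2C(C)(C)CCC[C@]21C | intermediate
13 | 7,8-diol, 7-OH syn, 8-OH anti, 6-OSiEt3 anti to C20 | C=C1[C@@](C)(O)[C@H](O)[C@@H](O[Si](CC)(CC)CC)[C@@H]2C(C)(C)CCC[C@]21C | intermediate
14 | 7-acetate of 13 | C=C1[C@@](C)(O)[C@H](OC(C)=O)[C@@H](O[Si](CC)(CC)CC)[C@@H]2C(C)(C)CCC[C@]21C | intermediate
15 | prop-2-yn-1-ol | C#CCO | starting material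
16 | (Z)-alkenylmagnesium alkoxide (Mg on C3 cis to CH2O) | Br[Mg]/C=C(C)\CO[Mg]Br | intermediate
17 | (Z)-3-iodo-2-methylprop-2-en-1-ol | OC/C(C)=C\I | intermediate
18 | (Z)-3-iodo-2-methylprop-2-enal | O=C/C(C)=C\I | intermediate
19 | (Z)-1-iodo-2-methylbuta-1,3-diene | C=C/C(C)=C\I | intermediate
20 | B-(C11-alkyl)-9-borabicyclo[3.3.1]nonane from 14 | C1CCC2CCCC1B2C[C@@H]1[C@@](C)(O)[C@H](OC(C)=O)[C@@H](O[Si](CC)(CC)CC)[C@@H]2C(C)(C)CCC[C@]21C | intermediate
21 | 6-O-triethylsilyl ether of the target | C=C/C(C)=C\C[C@@H]1[C@@](C)(O)[C@H](OC(C)=O)[C@@H](O[Si](CC)(CC)CC)[C@@H]2C(C)(C)CCC[C@]21C | intermediate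
22 | CNP0225877.2: (12Z)-labda-12,14-diene-6,7,8-triol 7-acetate of the 10R series (6-OH anti, 7-OAc syn, 8-OH anti, C11 syn to C20; H5 and H9 anti) | C=C/C(C)=C\C[C@@H]1[C@@](C)(O)[C@H](OC(C)=O)[C@@H](O)[C@@H]2C(C)(C)CCC[C@]21C | target

Total step count: 16 (13 on the main line, 3 for the dienyl iodide).
Longest linear sequence: 13 steps (steps 1–11, 15, 16).

Steps most likely to fail

1. Step 1. The diene populates its s-cis conformer poorly, so the cycloaddition may be slow. The strongly acidic catalyst may oligomerise the diene instead, and face selectivity may erode at the higher temperature then needed. Fallback: setting out from 1 and 2, the cycloaddition is run without a chiral catalyst under the mild Lewis acid ZnBr2 at high pressure (12 kbar, CH2Cl2, rt). Coordination at the unhindered carbonyl still controls the orientation, but the product is the racemate, that is 3 together with its mirror image, the ent-cis adduct F1. The enantiomers are separated by preparative chromatography on a chiral stationary phase, and the route is rejoined at 3.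

2. Step 3. The cis-fused ene-dione may be of comparable stability to the trans isomer, so equilibration may stop short, and prolonged base may degrade the ene-dione. Fallback: setting out from 4, kinetic control replaces thermodynamic control. Soft enolisation (t-BuMe2SiOTf, Et3N, CH2Cl2, −78 → 0 °C) gives the C5=C6 silyl dienol ether F2. Protodesilylation at low temperature (HF·pyridine, THF, −78 °C) protonates C5 axially from the face anti to C20 and the axial C4 methyl. This returns to the route at 5, which is reduced at once in step 4.

3. Step 15. The volatile, light-sensitive dienyl iodide may decompose or lose its Z geometry under palladium, while hydroboration of the methylene between two quaternary carbons is slow; the aqueous base may also cleave some acetate. Fallback: setting out from 14, the same borane 20 is coupled (Pd(dppf)Cl2, K3PO4, DMF) with the more robust iodo-alcohol 17, giving the (12Z)-allylic alcohol F3. MnO2 oxidation gives the (12Z)-enal F4, and Wittig methylenation (Ph3P=CH2, THF, −78 °C) builds the terminal vinyl group last, returning to the route at 21.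

Further compounds
F1 | step 1 | mirror image of 3, (4aR,8aS)-2,5,5,8a-tetramethyl-4a,5,8,8a-tetrahydronaphthalene-1,4-dione | O=C1C(C)=CC(=O)[C@@H]2C(C)(C)C=CC[C@@]21C
F2 | step 3 | C5=C6 tert-butyldimethylsilyl dienol ether of 4 | O=C1C(C)=CC(O[Si](C)(C)C(C)(C)C)=C2C(C)(C)CCC[C@]21C
F3 | step 15 | (12Z)-allylic alcohol from 20 and 17 (C14 = CH2OH), 6-OSiEt3, 7-OAc | OC/C(C)=C\C[C@@H]1[C@@](C)(O)[C@H](OC(C)=O)[C@@H](O[Si](CC)(CC)CC)[C@@H]2C(C)(C)CCC[C@]21C
F4 | step 15 | (12Z)-enal (C14 = CHO), 6-OSiEt3, 7-OAc | O=C/C(C)=C\C[C@@H]1[C@@](C)(O)[C@H](OC(C)=O)[C@@H](O[Si](CC)(CC)CC)[C@@H]2C(C)(C)CCC[C@]21C
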